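## Analysis of the target

The target 26 is a C2-symmetric, ether-linked dimer of a 7-hydroxyisoflavan. It contains two 3-arylchroman units (ring A fused to the pyran ring, ring B on C3), and the two rings B are joined by one oxygen between their C4' carbons. Each ring B is contiguously tetrasubstituted: C1' carries the chroman, C2' a methoxy group, C3' a free hydroxyl and C4' the diaryl ether oxygen. There are two stereocenters, C3 and C3'', both R. They lie ten bonds apart across the ether bridge, so neither can control the other; each must be set by a reagent, and incomplete selectivity produces a meso diastereomer as well as the enantiomer. C3 bears no heteroatom and is not next to a carbonyl group, so it cannot epimerise once set, but it also offers no handle for a directed reaction. The sensitive groups are the four phenols, two of them on the very electron-rich ring B; the methyl ethers and the diaryl ether are robust. The difficulties are the oxygen at the hindered C3' position, the differentiation of the two ring A oxygens (one becomes O1, one stays free) and, above all, the two remote, unfunctionalised tertiary stereocenters. The strategy rests on the substitution at C3: a CH that carries ring B, the C4 methylene and the C2 methylene bound to O1, which is what anti-Markovnikov addition of hydrogen (to C3) and a heteroatom (to C2) across a 1,1-disubstituted C3=C2 alkene leaves behind.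

## Retrosynthetic reasoning

**26 from 25.** The four phenols (two at C7, two at C3') are unmasked last. In 25 all four are benzyl ethers, so a single hydrogenolysis frees them without touching the diaryl ether, the methyl ethers or C3.

**25 from 24.** Each pyran ring is opened at O1–C2. C2 is primary and not stereogenic, so closing this bond by displacement of an activated primary alcohol by the ring A phenol cannot disturb C3. Cutting C8a–O1 instead would require a halide on ring A and a metal-catalysed aryl etherification. Cutting C4–C4a would require a C–C ring closure next to the stereocenter.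

**24 from 23, and 23 from 22.** The ring A oxygen that becomes O1 is carried as a MOM ether, the only acid-labile group, so it can be freed in the presence of the benzyl ethers. The primary alcohols of 23 come from the C2–B bonds of 22 by oxidation at a primary carbon, which again leaves C3 alone.

**22 from 20 and 21.** Both C3–H bonds and both C2–B bonds are cut together, which leads back to the bis(1,1-disubstituted alkene) 20 and pinacolborane 21. This is the place to cut because C3 has no neighbouring group that could steer a substrate-controlled reaction, whereas its three carbon substituents are exactly those of a hydroborated 2-aryl-3-arylpropene. The gain is that both stereocenters are created catalytically in one operation on a symmetrical, stereochemically blank substrate. The forward reaction has to place copper on the terminal carbon and hydride on one face of C3, twice.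

**20 from 13 and 19.** Each alkene is cut at C3–C1', an sp2–sp2 bond between the alkene and ring B. This divides 20 into one symmetrical core, the bis(boronate) 13, and two copies of one ring A piece, the alkenyl bromide 19. It also avoids methylenation of an enolisable benzyl aryl ketone. The forward reaction is a double Suzuki coupling that must not move the double bond into conjugation.

**19 from 16 and 17 (through 18), 16 from 15, 15 from 14.** The C4–C4a bond is cut. The aryl Grignard reagent 18 displaces the allylic bromide of 17 and leaves the vinylic bromide as the coupling handle. The bromide 16 comes from 14 by benzylation of the hydroxyl para to bromine (giving 15) and MOM protection of the hydroxyl ortho to bromine. The two groups must differ because one oxygen becomes O1 and the other the 7-hydroxyl.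

**13 from 12, 12 from 11, 11 from 9.** The C1'–B bond is traced back through the triflate 12 and the phenol 11 to the formyl group of 9. The aldehyde carbon is needed only to activate the ether-forming substitution, and afterwards it is excised by Dakin oxidation.

**9 from 8, 8 from 4, 4 from 3.** The two C3'–O bonds are cut. In the bis(acetal) 4 the C3' hydrogen is the only one flanked by two oxygen substituents (the methoxy group and the diaryl ether oxygen), so directed metalation should find it on both rings. The aldehydes are masked as acetals for this step and return on acidic work-up to give 8, which is benzylated to 9.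

**3 from 1 and 2.** The diaryl ether is cut at C4'–O. The para-formyl group of 1 makes fluoride displaceable by the phenoxide of 2, and because both partners have the same substitution the symmetrical ether 3 arises in one step.

## Alternatives that were turned down

**Alternative 1:** The two C3'–O bonds are disconnected last. The bis-isoflavan A2 has the diaryl ether, both chroman rings, both stereocenters and silyl-protected 7-hydroxyls, but hydrogen at C3'. It would be lithiated at both C3' positions with an alkyllithium–diamine base and oxygenated through a borate ester and alkaline peroxide to give A1, from which fluoride frees the 7-hydroxyls.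

- For it: C3'–H of A2 lies between the methoxy group and the ether oxygen, the same acidity argument that step 3 uses. Ring B never needs a protecting group at O3', and no tetra-oxygenated, oxidation-prone intermediate such as phenol 11 has to be handled. On those two points it is stronger than the chosen route.
- Against it: it does not make the stereocenters. A2 still needs both C3 centers from some other asymmetric reaction, so the real difficulty is untouched.
- Against it: the metalation is asked of the most advanced intermediate, which offers competing sites. C8 of each ring A also lies between two oxygens (O1 and the silyloxy group), the C4 and C2 methylenes are lateral sites, and an aryl anion next to a silyl ether invites oxygen-to-carbon silyl migration.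
- Comparison: the chosen route runs the same C–O bond formation in step 3 on a two-step intermediate in which only C3' is doubly activated. It pays one benzylation for that; the benzyl groups leave in the hydrogenolysis that is needed anyway.

**Alternative 2:** Ring A is built rather than bought. In each half C4a–C5, C7–C8 and O1–C8a are cut. The bis(methyl ketone) A4 has 5-aryl-6-silyloxyhexan-2-one arms with C3 already set. Treated with an alkoxide base and an acrylic ester, it would undergo Michael addition at the internal α-carbon (future C4a) and Claisen closure from the methyl group (future C8), giving a cyclohexane-1,3-dione on each arm. Acid would then remove the silyl groups and close both enol ethers to A3.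

- For it: four rings form in one flask, and the ring A oxygen pattern arises automatically. The regiochemical differentiation of two resorcinol oxygens (step 8 here) is not needed, and on that point it is stronger.
- Against it: the Michael donor must be the more substituted enolate of an unsymmetrical methyl ketone under equilibrating conditions, so methyl-side addition and double addition would give isomeric diones.
- Against it: C4a is an uncontrolled center, and A3 is still two oxidation levels below the target. A dehydrogenation of a vinylogous ester would have to be done in the presence of two electron-rich ring B units and several benzylic C–H bonds, followed by debenzylation.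
- Against it: A4 is itself an asymmetric synthesis problem (a γ-aryl δ-hydroxy ketone, twice).
- Comparison: the chosen route takes ring A from a commercial resorcinol in three steps, needs no redox adjustment, and makes the stereocenters in the step that defines the strategy.

**Alternative 3:** The C2–C3 bonds are cut, and C3 is made as the α-carbon of an arylacetic acid derivative. The bis(arylacetyl) imide A6, carrying two (S)-4-benzyloxazolidinones, would be enolised with TiCl4 and a tertiary amine and alkylated by the aryloxymethyl chloride A7 to give A5, the auxiliary shielding one enolate face.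

- For it: stereocontrol by a covalently bound auxiliary is the most predictable of all the options. The unwanted isomers are diastereomers while the auxiliary is attached and can be removed before it is cleaved. Here it is stronger than the chosen route, whose main stereochemical impurity is a meso isomer that differs only at remote centers. The O1–C2 bond also comes ready-made in A7.
- Against it: two equivalents of auxiliary are consumed, and arylacetyl imides enolise so readily that base or the reductive cleavage can erode the new center.
- Against it: A7 is a reactive chloromethyl aryl ether of an electron-rich phenol.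
- Against it: after the key step the pyran ring is still open. Reduction to the C4 alcohol, activation and an aryl-metal cyclisation from the ring A bromide (C4–C4a) must follow, and A6 itself requires a two-carbon homologation of both arms of aldehyde 9 and attachment of the auxiliary.
- Comparison: the chosen route replaces all of this by one catalytic step on an alkene made by cross-coupling, at the price of relying on catalyst control for both centers.

Key step: step 12

The enantiomer of DTBM-SEGPHOS used in step 12 is the one that delivers hydride to the face of each alkene that gives R at C3. It has to be identified on a model 2-aryl-3-arylpropene.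

## Route

Step 1
Reactants: 1 4-fluoro-2-methoxybenzaldehyde; 2 4-hydroxy-2-methoxybenzaldehyde
Product: 3 4,4'-oxybis(2-methoxybenzaldehyde)
Conditions: K2CO3, DMF, 120 °C
Reagents that add atoms: none
Why: Nucleophilic aromatic substitution; the para-formyl group stabilises the Meisenheimer adduct so the phenoxide of 2 displaces fluoride from 1, and neither aldehyde has α-hydrogens that carbonate could enolise.

Step 2
Reactants: 3 4,4'-oxybis(2-methoxybenzaldehyde)
Product: 4 4,4'-oxybis[1-(dimethoxymethyl)-2-methoxybenzene]
Conditions: HC(OMe)3, MeOH, p-TsOH·H2O (cat.), rt; then Et3N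
Reagents that add atoms: trimethyl orthoformate, COC(OC)OC; methanol, CO
Why: Acid-catalysed acetalisation driven by the orthoformate as water scavenger; the acetals make the aldehydes inert to the alkyllithium of step 3.

Step 3
Reactants: 4 4,4'-oxybis[1-(dimethoxymethyl)-2-methoxybenzene]
Product: 8 4,4'-oxybis(3-hydroxy-2-methoxybenzaldehyde), via 3,3'-dilithio bis-acetal 5 (not isolated), via bis(dimethyl boronate) 6 (not isolated), via bis-phenol bis-acetal 7 (not isolated)
Conditions: n-BuLi, TMEDA, THF, 0 °C; B(OMe)3, −78 °C to rt; 30% H2O2, aq NaOH, 0 °C; Na2SO3; then 2 M HCl, THF, rt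
Reagents that add atoms: n-butyllithium, [Li]CCCC (lithium of 5 only); trimethyl borate, COB(OC)OC (boron of 6 only); hydrogen peroxide, OO (phenol oxygens); water, O (aldehyde oxygens)
Why: Directed ortho-metalation; on each ring only the hydrogen between the methoxy group and the diaryl ether oxygen is flanked by two coordinating oxygens, and the 2,2'-dilithiation of a diaryl ether is a known mode. Borylation and peroxide oxidation turn C–Li into C–OH (a bridged borinate, if it forms, is oxidised to the same bis-phenol), and the acidic work-up after destroying the peroxide returns the aldehydes.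

Step 4
Reactants: 8 4,4'-oxybis(3-hydroxy-2-methoxybenzaldehyde)
Product: 9 4,4'-oxybis[3-(benzyloxy)-2-methoxybenzaldehyde]
Conditions: BnBr, K2CO3, DMF, 60 °C
Reagents that add atoms: benzyl bromide, BrCc1ccccc1
Why: Williamson etherification of the two phenols; a primary benzylic halide in a dipolar solvent alkylates even a phenoxide with two ortho substituents.

Step 5
Reactants: 9 4,4'-oxybis[3-(benzyloxy)-2-methoxybenzaldehyde]
Product: 11 4,4'-oxybis[3-(benzyloxy)-2-methoxyphenol], via bis(aryl formate) 10 (not isolated)
Conditions: mCPBA, CH2Cl2, 0 °C to rt; aq Na2S2O3 wash; then K2CO3, MeOH, rt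
Reagents that add atoms: 3-chloroperoxybenzoic acid, OOC(=O)c1cccc(Cl)c1
Why: Dakin-type Baeyer–Villiger oxidation; the aryl group, made electron-rich by ortho-methoxy and para-aryloxy donors, migrates in preference to hydride, and the formates are cleaved by methanolysis.

Step 6
Reactants: 11 4,4'-oxybis[3-(benzyloxy)-2-methoxyphenol]
Product: 12 bis(trifluoromethanesulfonate) of 11
Conditions: Tf2O, pyridine, CH2Cl2, 0 °C
Reagents that add atoms: trifluoromethanesulfonic anhydride, O=S(=O)(OS(=O)(=O)C(F)(F)F)C(F)(F)F
Why: O-Sulfonylation of both phenols; it converts the C1' oxygen into a leaving group for palladium and removes the oxidation-prone free phenol at once.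

Step 7
Reactants: 12 bis(trifluoromethanesulfonate) of 11
Product: 13 core bis(pinacol boronate): bis[3-(benzyloxy)-2-methoxy-4-(4,4,5,5-tetramethyl-1,3,2-dioxaborolan-2-yl)phenyl] ether
Conditions: B2pin2, Pd(dppf)Cl2, dppf, KOAc, 1,4-dioxane, 90 °C
Reagents that add atoms: bis(pinacolato)diboron, CC1(C)OB(OC1(C)C)B1OC(C)(C)C(C)(C)O1
Why: Miyaura borylation of aryl triflates; zerovalent palladium inserts into each C–OTf bond, and acetate mediates transmetalation with the diboron without triggering Suzuki homocoupling.

Step 8
Reactants: 14 4-bromoresorcinol
Product: 15 5-(benzyloxy)-2-bromophenol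
Conditions: BnBr (1.0 equiv), K2CO3 (1.05 equiv), acetone, rt to 40 °C
Reagents that add atoms: benzyl bromide, BrCc1ccccc1
Why: Williamson monoalkylation under limiting base; the hydroxyl para to bromine is the less hindered and the more nucleophilic of the two, so it should be alkylated preferentially, and the regioisomer and bis-ether are removed by chromatography.

Step 9
Reactants: 15 5-(benzyloxy)-2-bromophenol
Product: 16 4-(benzyloxy)-1-bromo-2-(methoxymethoxy)benzene
Conditions: MOMCl, i-Pr2NEt, CH2Cl2, 0 °C to rt
Reagents that add atoms: chloromethyl methyl ether, COCCl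
Why: Acetal-type protection of the remaining phenol; the MOM ether survives Grignard formation, both couplings and the copper hydride step, and is the one acid-labile group of the route.

Step 10
Reactants: 16 4-(benzyloxy)-1-bromo-2-(methoxymethoxy)benzene; 17 2,3-dibromopropene
Product: 19 4-(benzyloxy)-1-(2-bromoprop-2-en-1-yl)-2-(methoxymethoxy)benzene, via arylmagnesium bromide 18 (not isolated)
Conditions: Mg, THF, 45 °C; then CuI (5 mol %), 17, −20 °C to rt
Reagents that add atoms: magnesium, [Mg] (in 18 only)
Why: Grignard formation followed by copper-catalysed allylic substitution; direct and allylic-transposed attack on 17 give the same 2-bromoallyl arene, and the vinylic bromide is untouched.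

Step 11
Reactants: 13 core bis(pinacol boronate); 19 4-(benzyloxy)-1-(2-bromoprop-2-en-1-yl)-2-(methoxymethoxy)benzene (2.4 equiv)
Product: 20 bis(1,1-disubstituted alkene): bis{3-(benzyloxy)-2-methoxy-4-[3-(4-(benzyloxy)-2-(methoxymethoxy)phenyl)prop-1-en-2-yl]phenyl} ether
Conditions: Pd(OAc)2, SPhos, K3PO4, toluene/H2O (10:1), 70 °C
Reagents that add atoms: none
Why: Two-fold Suzuki–Miyaura coupling of an aryl boronate with an alkenyl bromide; the alkenyl bromide adds oxidatively with ease, and the bulky biaryl phosphine speeds transmetalation of the ortho-substituted boronate so that coupling outruns protodeboronation.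

Step 12
Reactants: 20 bis(1,1-disubstituted alkene); 21 pinacolborane (3 equiv)
Product: 22 (R,R)-bis(primary pinacol boronate): bis{3-(benzyloxy)-2-methoxy-4-[(2R)-1-(4-(benzyloxy)-2-(methoxymethoxy)phenyl)-3-(4,4,5,5-tetramethyl-1,3,2-dioxaborolan-2-yl)propan-2-yl]phenyl} ether
Conditions: CuCl (10 mol %), DTBM-SEGPHOS (11 mol %, enantiomer as required for R at C3), NaOt-Bu (20 mol %), toluene, rt
Reagents that add atoms: none
Why: NaOt-Bu turns CuCl and the bisphosphine into LCuOt-Bu, which 21 converts into the monovalent copper hydride LCuH; this adds syn across each C3=C2 bond with hydride to C3 and copper to the terminal C2 (the enantio-determining step), and σ-bond metathesis of the primary alkylcopper with 21 forms the C2–B bond and returns LCuH. The closest known reaction type is the copper hydride-catalysed anti-Markovnikov enantioselective hydroboration of 1,1-disubstituted aryl alkenes with pinacolborane, applied here to two alkenes of one molecule. No ring closes. Each C3 stereocenter is set by the ligand alone, whose chiral pocket distinguishes the twisted, ortho-methoxy-substituted ring B from the flexible CH2-aryl group on the other side of the alkene. Regioselectivity is required and follows from the 1,1-disubstitution: copper at C3 would be a tertiary center that the bulky ligand cannot accommodate, and the ortho-methoxy twist removes most of the benzylic stabilisation that would favour it. Chemoselectivity is secured because the substrate has no carbonyl group, aryl halide or β-leaving group; benzyl, MOM, methyl and diaryl ethers are inert to LCuH. Since the two remote alkenes react independently, most minor-face additions end up in the meso diastereomer, so the (R,R) product should be enantiomerically purer than one event alone would make it, at the cost of a meso impurity to be removed at 23 or 25.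

Step 13
Reactants: 22 (R,R)-bis(primary pinacol boronate)
Product: 23 (R,R)-diol: bis{3-(benzyloxy)-4-[(2R)-1-hydroxy-3-(4-(benzyloxy)-2-(methoxymethoxy)phenyl)propan-2-yl]-2-methoxyphenyl} ether
Conditions: NaBO3·4H2O, THF/H2O (1:1), rt
Reagents that add atoms: sodium perborate tetrahydrate, [Na+].[O-]OB=O.O.O.O.O
Why: Oxidation of the alkyl boronates by 1,2-migration of the primary carbon from boron to oxygen; the reaction is at C2 only, so C3 is not touched, and the mild perborate leaves the MOM and benzyl ethers alone.

Step 14
Reactants: 23 (R,R)-diol
Product: 24 (R,R)-diol bis-phenol: bis{3-(benzyloxy)-4-[(2R)-1-hydroxy-3-(4-(benzyloxy)-2-hydroxyphenyl)propan-2-yl]-2-methoxyphenyl} ether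
Conditions: conc. HCl (cat.), MeOH/THF (2:1), 45 °C
Reagents that add atoms: none
Why: Acid-catalysed acetal exchange removes both MOM groups as dimethoxymethane, which also keeps the released formaldehyde equivalent away from the electron-rich rings; benzyl ethers, primary alcohols and the non-acidic C3 are stable.

Step 15
Reactants: 24 (R,R)-diol bis-phenol
Product: 25 (3R,3''R)-tetrabenzyl ether of the target: bis[3-(benzyloxy)-4-((3R)-7-(benzyloxy)chroman-3-yl)-2-methoxyphenyl] ether
Conditions: PPh3, DIAD, THF (0.01 M), 0 °C to rt
Reagents that add atoms: none
Why: Double intramolecular Mitsunobu etherification; each primary alcohol is activated as its alkoxyphosphonium ion and displaced by the neighbouring ring A phenol in a 6-exo-tet closure of O1–C2. The reaction center is the non-stereogenic C2, so C3 keeps its configuration, and the only other oxygens are benzyl-protected.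

Step 16
Reactants: 25 (3R,3''R)-tetrabenzyl ether of the target
Product: 26 the target, (3R,3''R)-bis[2-hydroxy-4-(7-hydroxychroman-3-yl)-3-methoxyphenyl] ether
Conditions: H2 (1 atm), 10% Pd/C, EtOAc/MeOH (1:1), rt
Reagents that add atoms: none
Why: Hydrogenolysis of the four benzylic C–O bonds; the aryl–O–alkyl bond of the chroman, the diaryl ether and the methyl ethers are not benzylic C–O bonds and stay intact.

## Compound list

1 | 4-fluoro-2-methoxybenzaldehyde | COc1cc(F)ccc1C=O | starting material
2 | 4-hydroxy-2-methoxybenzaldehyde | COc1cc(O)ccc1C=O | starting material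
3 | 4,4'-oxybis(2-methoxybenzaldehyde) | COc1cc(Oc2ccc(C=O)c(OC)c2)ccc1C=O | intermediate
4 | 4,4'-oxybis[1-(dimethoxymethyl)-2-methoxybenzene] | COc1cc(Oc2ccc(C(OC)OC)c(OC)c2)ccc1C(OC)OC | intermediate
5 | 3,3'-dilithio derivative of 4 (lithium between the methoxy group and the ether oxygen on each ring) | COc1c([Li])c(Oc2ccc(C(OC)OC)c(OC)c2[Li])ccc1C(OC)OC | intermediate (not isolated)
6 | bis(dimethyl boronate) from 5 | COc1c(B(OC)OC)c(Oc2ccc(C(OC)OC)c(OC)c2B(OC)OC)ccc1C(OC)OC | intermediate (not isolated)
7 | 6,6'-oxybis[3-(dimethoxymethyl)-2-methoxyphenol] | COc1c(O)c(Oc2ccc(C(OC)OC)c(OC)c2O)ccc1C(OC)OC | intermediate (not isolated)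
8 | 4,4'-oxybis(3-hydroxy-2-methoxybenzaldehyde) | COc1c(O)c(Oc2ccc(C=O)c(OC)c2O)ccc1C=O | intermediate
9 | 4,4'-oxybis[3-(benzyloxy)-2-methoxybenzaldehyde] | COc1c(OCc2ccccc2)c(Oc2ccc(C=O)c(OC)c2OCc2ccccc2)ccc1C=O | intermediate
10 | bis(aryl formate) from 9 (formyloxy in place of each formyl group) | COc1c(OCc2ccccc2)c(Oc2ccc(OC=O)c(OC)c2OCc2ccccc2)ccc1OC=O | intermediate (not isolated)
11 | 4,4'-oxybis[3-(benzyloxy)-2-methoxyphenol] | COc1c(OCc2ccccc2)c(Oc2ccc(O)c(OC)c2OCc2ccccc2)ccc1O | intermediate
12 | bis(trifluoromethanesulfonate) of 11 | COc1c(OCc2ccccc2)c(Oc2ccc(OS(=O)(=O)C(F)(F)F)c(OC)c2OCc2ccccc2)ccc1OS(=O)(=O)C(F)(F)F | intermediate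
13 | bis[3-(benzyloxy)-2-methoxy-4-(4,4,5,5-tetramethyl-1,3,2-dioxaborolan-2-yl)phenyl] ether | COc1c(OCc2ccccc2)c(Oc2ccc(B3OC(C)(C)C(C)(C)O3)c(OC)c2OCc2ccccc2)ccc1B1OC(C)(C)C(C)(C)O1 | intermediate
14 | 4-bromoresorcinol (4-bromobenzene-1,3-diol) | Oc1ccc(Br)c(O)c1 | starting material
15 | 5-(benzyloxy)-2-bromophenol | Oc1cc(OCc2ccccc2)ccc1Br | intermediate
16 | 4-(benzyloxy)-1-bromo-2-(methoxymethoxy)benzene | COCOc1cc(OCc2ccccc2)ccc1Br | intermediate
17 | 2,3-dibromopropene | C=C(Br)CBr | starting material
18 | [4-(benzyloxy)-2-(methoxymethoxy)phenyl]magnesium bromide | COCOc1cc(OCc2ccccc2)ccc1[Mg]Br | intermediate (not isolated)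
19 | 4-(benzyloxy)-1-(2-bromoprop-2-en-1-yl)-2-(methoxymethoxy)benzene | COCOc1cc(OCc2ccccc2)ccc1CC(Br)=C | intermediate
20 | bis{3-(benzyloxy)-2-methoxy-4-[3-(4-(benzyloxy)-2-(methoxymethoxy)phenyl)prop-1-en-2-yl]phenyl} ether | COc1c(C(=C)Cc2ccc(OCc3ccccc3)cc2OCOC)ccc(Oc2ccc(C(=C)Cc3ccc(OCc4ccccc4)cc3OCOC)c(OC)c2OCc2ccccc2)c1OCc1ccccc1 | intermediate
21 | pinacolborane (4,4,5,5-tetramethyl-1,3,2-dioxaborolane) | CC1(C)OBOC1(C)C | starting material
22 | (R,R)-bis(primary pinacol boronate): each alkene of 20 converted into a (2R)-CH(CH2Bpin) unit | COc1c([C@@H](Cc2ccc(OCc3ccccc3)cc2OCOC)CB2OC(C)(C)C(C)(C)O2)ccc(Oc2ccc([C@@H](Cc3ccc(OCc4ccccc4)cc3OCOC)CB3OC(C)(C)C(C)(C)O3)c(OC)c2OCc2ccccc2)c1OCc1ccccc1 | intermediate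
23 | (R,R)-diol: the two Bpin groups of 22 replaced by OH | COc1c([C@@H](Cc2ccc(OCc3ccccc3)cc2OCOC)CO)ccc(Oc2ccc([C@@H](Cc3ccc(OCc4ccccc4)cc3OCOC)CO)c(OC)c2OCc2ccccc2)c1OCc1ccccc1 | intermediate
24 | (R,R)-diol bis-phenol: 23 without the two MOM groups | COc1c([C@@H](Cc2ccc(OCc3ccccc3)cc2O)CO)ccc(Oc2ccc([C@@H](Cc3ccc(OCc4ccccc4)cc3O)CO)c(OC)c2OCc2ccccc2)c1OCc1ccccc1 | intermediate
25 | bis[3-(benzyloxy)-4-((3R)-7-(benzyloxy)chroman-3-yl)-2-methoxyphenyl] ether | COc1c([C@@H]2COc3cc(OCc4ccccc4)ccc3C2)ccc(Oc2ccc([C@@H]3COc4cc(OCc5ccccc5)ccc4C3)c(OC)c2OCc2ccccc2)c1OCc1ccccc1 | intermediate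
26 | CNP0116832.1, (3R,3''R)-bis[2-hydroxy-4-(7-hydroxychroman-3-yl)-3-methoxyphenyl] ether | COc1c([C@@H]2COc3cc(O)ccc3C2)ccc(Oc2ccc([C@@H]3COc4cc(O)ccc4C3)c(OC)c2O)c1O | target

## Step count and risks

Total: 16 steps. Longest linear sequence: 13 steps (steps 1–7 and 11–16); the ring A piece 19 is made in a three-step branch (steps 8–10).

**Step 12 (key step).** The most likely failure is incomplete facial discrimination at one of the two alkenes, which puts material into the meso diastereomer. The meso isomer differs from the product only at two remote centers and may be hard to separate. The hindered alkene, with its ortho-methoxy group, may also react slowly. Fallback: the stereocenter is set by dynamic kinetic resolution instead of hydrocupration.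
- Alkene 20 is hydroborated without stereocontrol (9-BBN, THF; then NaBO3·4H2O) to the stereorandom diol F1.
- F1 is oxidised with Dess–Martin periodinane to the bis(α-aryl aldehyde) F2, whose α-centers racemise by enolisation.
- F2 is hydrogenated under base with a chiral diphosphine–diamine catalyst of divalent ruthenium, for example the matched complex RuCl2(SDP)(trans-DACH), KOt-Bu, H2, i-PrOH, the enantiomer being chosen on a model. One aldehyde enantiomer is reduced faster while the other equilibrates, and the route is rejoined at diol 23.

**Step 3.** The second lithiation may be incomplete, or part of the metalation may go ortho to the acetal, giving mono-oxygenated or mis-oxygenated material. Fallback: each ring is oxygenated before the ether is made.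
- Aldehyde 1 is converted into its dimethyl acetal F3.
- F3 is lithiated at −78 °C at the carbon between fluorine and methoxy, then borylated, oxidised and hydrolysed to 4-fluoro-3-hydroxy-2-methoxybenzaldehyde F4.
- F4 is benzylated to 3-(benzyloxy)-4-fluoro-2-methoxybenzaldehyde F5.
- Half of F5 is converted with acetohydroxamic acid and K2CO3 in DMSO into 3-(benzyloxy)-4-hydroxy-2-methoxybenzaldehyde F6.
- F5 and F6 are joined by nucleophilic aromatic substitution (Cs2CO3, DMSO, 120 °C), which gives 9 directly.

**Step 11.** The electron-rich, ortho-substituted boronate may protodeboronate before it couples, and palladium hydride may move the double bond into conjugation with both rings. Fallback: the polarity of the coupling is reversed.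
- Bromide 19 is borylated (B2pin2, PdCl2(PPh3)2, PPh3, KOPh, toluene, 50 °C) to the alkenyl pinacol boronate F7.
- F7 is coupled with the bis(triflate) 12 (Pd(OAc)2, SPhos, K3PO4) to give 20. Compound 13 is no longer needed.

**Step 15.** Intermolecular etherification, or alkylation of the reduced azodicarboxylate, may compete with the two ring closures. Fallback: a stepwise Williamson closure.
- Diol 23 is mesylated (MsCl, Et3N) to the bis(mesylate) F8.
- The MOM groups of F8 are removed with HCl in methanol to give the bis(mesylate) bis-phenol F9.
- F9 is cyclised with K2CO3 in DMF by phenoxide displacement to give 25.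

**Step 8.** The monobenzylation may give a poor regiochemical preference, because the hydroxyl next to bromine is the more acidic one. Fallback: the bromine is introduced by electrophilic substitution.
- 3-(Benzyloxy)phenol F10 is acetylated to 3-(benzyloxy)phenyl acetate F11.
- F11 is brominated with NBS in acetonitrile para to the stronger donor, the benzyloxy group, to give 5-(benzyloxy)-2-bromophenyl acetate F12.
- Methanolysis of F12 (K2CO3, MeOH) gives 15.

## Further compounds

F1 | step 12 | stereorandom diol (23 without defined configuration) | COc1c(C(Cc2ccc(OCc3ccccc3)cc2OCOC)CO)ccc(Oc2ccc(C(Cc3ccc(OCc4ccccc4)cc3OCOC)CO)c(OC)c2OCc2ccccc2)c1OCc1ccccc1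
F2 | step 12 | bis(α-aryl aldehyde), configurationally labile | COc1c(C(Cc2ccc(OCc3ccccc3)cc2OCOC)C=O)ccc(Oc2ccc(C(Cc3ccc(OCc4ccccc4)cc3OCOC)C=O)c(OC)c2OCc2ccccc2)c1OCc1ccccc1
F3 | step 3 | 1-(dimethoxymethyl)-4-fluoro-2-methoxybenzene | COc1cc(F)ccc1C(OC)OC
F4 | step 3 | 4-fluoro-3-hydroxy-2-methoxybenzaldehyde | COc1c(O)c(F)ccc1C=O
F5 | step 3 | 3-(benzyloxy)-4-fluoro-2-methoxybenzaldehyde | COc1c(OCc2ccccc2)c(F)ccc1C=O
F6 | step 3 | 3-(benzyloxy)-4-hydroxy-2-methoxybenzaldehyde | COc1c(OCc2ccccc2)c(O)ccc1C=O
F7 | step 11 | 2-{3-[4-(benzyloxy)-2-(methoxymethoxy)phenyl]prop-1-en-2-yl}-4,4,5,5-tetramethyl-1,3,2-dioxaborolane | COCOc1cc(OCc2ccccc2)ccc1CC(=C)B1OC(C)(C)C(C)(C)O1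
F8 | step 15 | (R,R)-bis(methanesulfonate) of 23 | COc1c([C@@H](Cc2ccc(OCc3ccccc3)cc2OCOC)COS(C)(=O)=O)ccc(Oc2ccc([C@@H](Cc3ccc(OCc4ccccc4)cc3OCOC)COS(C)(=O)=O)c(OC)c2OCc2ccccc2)c1OCc1ccccc1
F9 | step 15 | (R,R)-bis(methanesulfonate) bis-phenol (F8 without MOM groups) | COc1c([C@@H](Cc2ccc(OCc3ccccc3)cc2O)COS(C)(=O)=O)ccc(Oc2ccc([C@@H](Cc3ccc(OCc4ccccc4)cc3O)COS(C)(=O)=O)c(OC)c2OCc2ccccc2)c1OCc1ccccc1
F10 | step 8 | 3-(benzyloxy)phenol | Oc1cccc(OCc2ccccc2)c1
F11 | step 8 | 3-(benzyloxy)phenyl acetate | CC(=O)Oc1cccc(OCc2ccccc2)c1
F12 | step 8 | 5-(benzyloxy)-2-bromophenyl acetate | CC(=O)Oc1cc(OCc2ccccc2)ccc1Br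
A1 | alternative 1 | (3R,3''R)-target as its bis(7-O-triisopropylsilyl ether) | COc1c([C@@H]2COc3cc(O[Si](C(C)C)(C(C)C)C(C)C)ccc3C2)ccc(Oc2ccc([C@@H]3COc4cc(O[Si](C(C)C)(C(C)C)C(C)C)ccc4C3)c(OC)c2O)c1O
A2 | alternative 1 | (3R,3''R)-bis[3-methoxy-4-(7-(triisopropylsilyloxy)chroman-3-yl)phenyl] ether (A1 with hydrogen at both C3') | COc1c([C@@H]2COc3cc(O[Si](C(C)C)(C(C)C)C(C)C)ccc3C2)ccc(Oc2ccc([C@@H]3COc4cc(O[Si](C(C)C)(C(C)C)C(C)C)ccc4C3)c(OC)c2)c1
A3 | alternative 2 | bis(3-aryl-2,3,4,4a,5,6-hexahydro-7H-chromen-7-one), 3R at both C3, C4a epimers | COc1c([C@@H]2COC3=CC(=O)CCC3C2)ccc(Oc2ccc([C@@H]3COC4=CC(=O)CCC4C3)c(OC)c2OCc2ccccc2)c1OCc1ccccc1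
A4 | alternative 2 | bis(methyl ketone): bis{3-(benzyloxy)-4-[(2R)-1-(tert-butyldimethylsilyloxy)-5-oxohexan-2-yl]-2-methoxyphenyl} ether | COc1c([C@@H](CCC(C)=O)CO[Si](C)(C)C(C)(C)C)ccc(Oc2ccc([C@@H](CCC(C)=O)CO[Si](C)(C)C(C)(C)C)c(OC)c2OCc2ccccc2)c1OCc1ccccc1
A5 | alternative 3 | bis-alkylated imide, R at both new centers, (S)-4-benzyloxazolidinone auxiliaries | COc1c([C@@H](C(=O)N2C(=O)OC[C@@H]2Cc2ccccc2)COc2cc(OCc3ccccc3)ccc2Br)ccc(Oc2ccc([C@@H](C(=O)N3C(=O)OC[C@@H]3Cc3ccccc3)COc3cc(OCc4ccccc4)ccc3Br)c(OC)c2OCc2ccccc2)c1OCc1ccccc1
A6 | alternative 3 | bis(arylacetyl) imide of (S)-4-benzyloxazolidinone | COc1c(CC(=O)N2C(=O)OC[C@@H]2Cc2ccccc2)ccc(Oc2ccc(CC(=O)N3C(=O)OC[C@@H]3Cc3ccccc3)c(OC)c2OCc2ccccc2)c1OCc1ccccc1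
A7 | alternative 3 | 4-(benzyloxy)-1-bromo-2-(chloromethoxy)benzene | ClCOc1cc(OCc2ccccc2)ccc1Br
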